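**Substrate balance.** Substrate is conserved: counted by the substrate in them, substrate, target, over-reacted product and self-condensation product sum to the charge at every moment.

substrate 1.4 M; gas phase 200 mM (held); time 5.0 min

    gas phase ⇌ dissolved gas, rate k1*(csat - [dissolved gas]) (k1 = 0.068 s⁻¹, csat = 200 mM)
    substrate + dissolved gas → target (k2 = 0.66 M⁻¹ s⁻¹)
    dissolved gas + target → over-reacted product (k3 = 0.031 M⁻¹ s⁻¹)
    dissolved gas ⇌ dormant form (K4 = 21, k4 = 0.0036 s⁻¹)
    dissolved gas → decomposed reagent (k5 = 6.0 × 10⁻⁴ s⁻¹)
    2 substrate → self-condensation product (k6 = 3.4 × 10⁻⁴ M⁻¹ s⁻¹)

- a species is counted by the substrate in it: one self-condensation product counts as two
- a doubled species enters its step squared and goes two at a time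
- at the start none of the gas is dissolved
- run time (flask): 5.0 min

1. amount of target at 5.0 min, in percent of the substrate charged
2. the change that raises the amount of target at 5.0 min, in percent of the substrate charged most ("none" if none brings more than 2 percentage points) (east / north-east / none)
3. amount of target at 5.0 min, in percent of the substrate charged, after north-east

**End state.** Each substrate can take up two dissolved gas, and step 1 can deliver at most 291% of the charge by 5.0 min into a solution kept empty, more than two charges. Target is therefore a way station, and the question is how far the flask gets towards over-reacted product.

**Exposure number.** At the charged concentration, substrate consumes dissolved gas by step 2 with a half-life of 0.75 s, shorter than the transfer time of 14.7 s, so while substrate lasts transfer is the rate-limiting step, and this reckoning turns the flask's charge into target in about 1.72 min. Afterwards, with target taken at the full charge, transfer balances over-reaction at 0.610 of saturation. The flask's exposure number is 0.746: the rate constant of step 3 times that gas level times the time left after the feed. The share of target surviving is exp(−N), here 47.4%.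

**One number enough?** East gives 1.17, so 31.0%. North-east gives 1.88, so 15.3%. Both fall below the figure reckoned for the unchanged flask, so this reckoning says none. The number omits self-condensation, whose first half-life by that step alone, 17.5 min, is longer than the feed, and it holds the gas level fixed.

**Forecast.** The forecast gave 45% (40% to 50%), none, and 11% (8% to 15%) after north-east, both figures lower than this reckoning's, on the ground that “More gas supply by either change only speeds that over-reaction”.

**Result.** The flask gives 45.3%; best is none (east −16 percentage points, north-east −34 points); north-east gives 10.9%. At 5.00 min the flask held 0.147 M dissolved gas, above the reckoned 0.122 M. Read back as minus the logarithm of the target share, the exposure is 0.792 in the flask against the reckoned 0.746, and 2.22 after north-east against 1.88.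

**Earlier reading.** Read at 3.0 min, the neighbour flask has a reckoned exposure of 0.292, so 74.7% target. It gives 75.1%.

The constants used here were chosen freely; the result is computed.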